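## Structural features

The target, C30H22O17, is a linear chain of five benzene rings (A to E in the order of the SMILES string) joined only by four diaryl ether oxygens. It has no stereocentre, so no stereocentres stand next to each other, and no ring other than the five benzenes. Ring A is a 2,4,6-trihydroxyphenoxy group. Ring B is a 1,2,3,5-tetraoxygenated benzene with the ring A oxygen on C1 and the ring C oxygen on C2. Ring C is a 1,2,3,5-tetraoxygenated benzene whose central oxygen (on C4, between two hydroxylated carbons) leads to ring D and whose para oxygen (on C1, between two C–H) leads to ring B. Ring D is pentaoxygenated with a single C–H, and ring E is a 3,4,5-trihydroxyphenoxy group. The thirteen free phenolic hydroxyls, including the pyrogallol units of rings D and E, make the compound prone to oxidation by air, above all in base, so they must stay alkylated until the last step. The real difficulty is the four electron-rich, crowded aryl–O–aryl bonds: each ether oxygen is bonded on one side to a carbon flanked by two oxygen-bearing carbons (C1 of ring A, C2 of ring B, C4 of ring C, C2 of ring D). The C–D ether is the worst, because its ring D carbon also has an ortho aryloxy group. The key step exploits ring C: the ring D oxygen is alkylated while C4 is still the sp3 carbon of a cyclobutenone, and ring C is then built around that carbon, so its C4–O bond is never made by coupling and its three other oxygens arrive as free phenol, ethyl ether and silyl ether.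

## Logic of the disconnections

32 to 31. The thirteen O–H bonds of 32 are traced back to eleven O–methyl and two O–ethyl bonds. The free polyphenol oxidises easily, so it is released last. Every earlier compound is then a stable polyether. The forward step must cleave two kinds of alkyl–O bond, leave the four aryl–O–aryl bonds alone and exclude oxygen.

31 to 26 and 30. The ring B C2–O bond of the B–C ether is cut. The oxygen stays with ring C, where it sits on the unhindered para carbon, so the hindrance is confined to the ring B partner. The pentamer falls into a three-ring and a two-ring half. The forward step must activate a C–Br bond flanked by two oxygen substituents on an electron-rich ring.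

30 to 28 and 29, and 28 to 27. The ring B C1–O bond of the A–B ether and the ring B C2–Br bond are cut. Ring A is taken whole as a phenol, and two different halogens on ring B fix the order in which its two ethers are made. All three pieces are simple benzene derivatives. The forward steps must brominate 27 next to iodine and couple at iodine before bromine.

26 to 25 to 24. The para O–H of ring C is traced to an O–Si bond, and one O–ethyl bond to the O–H of 24. The annulation delivers the three ring C oxygens already differentiated; the free one is capped with the same ethyl group as its twin, which makes ring C symmetrical. No extra protecting group is introduced. The alkylation must leave the aryl silyl ether intact and the fluoride step must touch nothing else.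

24 to 14 and 19 (key disconnection). Three C–C bonds of ring C are cut: phenol carbon to its CH neighbour, silyloxy carbon to the other CH, and phenol carbon to the aryloxy carbon. With ring C removed, its doubly flanked aryl–O bond becomes an ordinary alkyl–O bond on the sp3 carbon of 14. The structures of 14, 19 and 24 agree atom for atom with this mechanism and need no correction. The forward step needs a single orientation of ketene and alkyne and partners that survive heating.

19 to 15, 16 and 17. The C≡C bond and the O–Si bond are cut; one alkyne carbon comes from 15 and the other from 16. For the unsubstituted alkyne the ester has to be a formate. The forward step must silylate oxygen, not carbon, and must control the base in the presence of a terminal alkyne.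

14 to 10 and 11, through 12 and 13. Two bonds of the four-membered ring are cut: carbonyl carbon to CH, and aryloxy carbon to ethoxy carbon. This is the retron of a ketene–alkyne [2+2] cycloaddition and leads to an aryloxyacetic acid and a commercial alkyne. The ketene must be trapped faster than it dimerises.

10 to 9, and 9 to 7 and 8. The acid is traced to its methyl ester, and the ring E C1–O bond of the D–E ether is cut. The hindered oxygen belongs to the ring D phenol and the ring E partner has free ortho positions, the polarity an oxidative copper coupling tolerates. The forward step must accept an oxidisable, doubly flanked phenol next to an ester.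

7 to 5 to 3, and 3 to 1 and 2. The ring D C2–O bond is traced to a C2–CHO bond (oxygen insertion), the formyl group to a C–H bond, and the O–CH2 bond is cut. The oxyacetate chain is put on first, so it serves both as the future ketene and as the protection of this oxygen; this removes the protection and deprotection of a free ring D–E phenol. Formylation has only one possible site by symmetry, and the peracid step needs aryl migration.

## Other disconnections considered

Alternative 1: The cut removes both ether bonds of ring C at once, the ring B C2–O bond and the ring D C1–O bond. It leaves 2,6-dimethoxybenzene-1,4-diol A2 as a central dinucleophile, the ring A–B fluoro aldehyde A3 and the ring D–E fluoro aldehyde A4. Forward, the unhindered oxygen of A2 would displace fluoride from A3 under K2CO3, and the doubly flanked oxygen would then displace fluoride from A4 under Cs2CO3 in the same pot to give dialdehyde A1. Two Baeyer–Villiger oxidations and a global dealkylation would follow.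
- In its favour: three fragments meet in one operation; addition–elimination at a fluoride para to a formyl group is a dependable way to a crowded diaryl ether; each formyl group is a latent hydroxyl exactly where rings B and D need one; no ketene or ynol ether is handled.
- Against it here: the second substitution is the worst case of the molecule, a doubly flanked phenoxide attacking a carbon with an ortho aryloxy group. The formyl group of A4 lies between two methoxy groups and is twisted out of conjugation, which weakens its activation. A2 is a hydroquinone that oxidises readily in base. A3 and A4 are themselves demanding: the A–B ether of A3 is meta to the formyl group and cannot be made by the same reaction, and A4 is a pentasubstituted benzaldehyde.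
- Comparison: both plans treat ring C as the hub, but here ring C is bought and both its ethers are made by intermolecular coupling, whereas the chosen plan grows ring C on the ring D oxygen. Mechanistically a polar two-step substitution stands against a pericyclic cascade. The substitution is the more routinely practised reaction, and in convergence and in operations after the fragments are in hand (about three against six from 14) the alternative is the better. The chosen plan is preferred because it avoids the hindered C–D coupling and the late oxidation of two aldehydes on the complete pentamer, at the price of a longer linear sequence.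

Alternative 2: The cut lies inside ring A. The C–C bond between the carboxylate-bearing carbon and a neighbouring hydroxyl-bearing carbon of A5 is broken, which unfolds ring A into the acyclic dimethyl 2-aryloxy-3,5-dioxoheptanedioate A6, bound through its C2 oxygen to ring B. Forward, base would form the polyanion of A6, C6 would attack the C1 ester in a Claisen condensation, and enolisation would give the phloroglucinol carboxylate A5. Hydrolysis, decarboxylation and dealkylation would follow.
- In its favour: like the chosen key step, it makes the doubly flanked aryl–O bond of a ring as an alkyl–O bond before the ring exists. The three ring A oxygens emerge as free hydroxyls, which is what ring A needs. The reagents are simple and free of transition metals.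
- Against it here: the one ring construction is spent on the terminal ring, which can be bought as 29. The B–C, C–D and D–E ethers are left to other methods, since A6 presupposes that rings B to E are already joined. A 3,5-dioxo ester can also close through oxygen (lactonisation) or by aldol modes. Strongly basic polyanion chemistry would be applied late to the most valuable intermediate, and the ester must afterwards be removed.
- Comparison: the two plans apply the same structural idea to different rings. For a ring whose three oxygens need not be told apart, the Claisen closure is the equal of the benzannulation and the better in simplicity of reagents. Ring C needs its para oxygen differentiated, which the pericyclic route supplies and an ionic closure to a symmetrical triol would not. An ionic condensation driven by aromatisation stands against concerted electrocyclic steps steered by alkyne polarisation. In step economy it is weaker here, because a one-step coupling of a commercial ring A is replaced by a chain construction at the end.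

Alternative 3: The cut removes two peripheral C–O bonds, the para hydroxyl of ring A and the C5 hydroxyl of ring B, and traces them to C–H bonds of the less oxygenated pentamer A8. Forward, [Ir(OMe)(cod)]2 with 4,4'-di-tert-butyl-2,2'-bipyridine and B2pin2 would borylate the only two C–H positions of A8 without an ortho substituent, one on ring A and one on ring B. H2O2 would then convert both C–B bonds into the hydroxyls of A7, and dealkylation would give the target.
- In its favour: the regiochemistry is governed by sterics and is easy to predict, since every other aromatic C–H of A8 is flanked by an oxygen substituent. Rings A and B would come from cheaper, less oxygenated building blocks. A ring B electrophile lacking the para oxygen would be less electron-rich, which should ease its etherification.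
- Against it here: the step forms none of the four hindered ether bonds, so the central problem is only moved. Two borylations must both go to completion on a large, Lewis-basic polyether, with the risk of partly functionalised mixtures. Two operations are added at the end.
- Comparison: it addresses the periphery, whereas the chosen key step builds ring C and the C–D ether; it is metal-catalysed C–H activation against a thermal pericyclic cascade. In predictability of regiochemistry it is the equal of the chosen key step, and in easing the coupling that forms the B–C ether it may be the better. It is a possible complement more than a rival, and it was not adopted because it lengthens the end game without simplifying the bonds that are hard to make.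

Key step: step 8

Remark: 14, 21 and 23 each carry one sp3 stereocentre and are racemic; this has no consequence, because that carbon becomes aromatic in 24. In names, ArO stands for the 3,4,5-trimethoxy-2-(3,4,5-trimethoxyphenoxy)phenoxy group (rings D and E).

## Route

Step 1
Reactants: 1 3,4,5-trimethoxyphenol; 2 methyl bromoacetate
Product: 3 methyl 2-(3,4,5-trimethoxyphenoxy)acetate
Conditions: K2CO3, acetone, reflux
Reagents that add atoms: none
Why: Williamson O-alkylation of the only phenol by a reactive α-halo ester. The oxyacetate later supplies the ketene carbons and meanwhile masks this oxygen.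

Step 2
Reactants: 3 methyl 2-(3,4,5-trimethoxyphenoxy)acetate
Product: 5 methyl 2-(2-formyl-3,4,5-trimethoxyphenoxy)acetate, via iminium chloride 4 (not isolated)
Conditions: POCl3, DMF, 0 → 60 °C; then ice-water
Reagents that add atoms: N,N-dimethylformamide, CN(C)C=O; water, O
Why: Vilsmeier–Haack formylation. The two free ring positions are equivalent and each is ortho or para to three oxygens, so only one regioisomer can form, and the formyl group deactivates the ring against a second attack.

Step 3
Reactants: 5 methyl 2-(2-formyl-3,4,5-trimethoxyphenoxy)acetate
Product: 7 methyl 2-(2-hydroxy-3,4,5-trimethoxyphenoxy)acetate, via aryl formate 6 (not isolated)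
Conditions: mCPBA, CH2Cl2, 0 °C → rt; aq NaHCO3 wash; then K2CO3 (cat.), MeOH, rt, argon
Reagents that add atoms: 3-chloroperoxybenzoic acid, OOC(=O)c1cccc(Cl)c1
Why: Baeyer–Villiger oxidation of an aldehyde flanked by two alkoxy groups, in which the electron-rich aryl group migrates, followed by methanolysis of the formate. Any lactone formed between the phenol and the neighbouring ester is reopened by methanol under the same conditions.

Step 4
Reactants: 7 methyl 2-(2-hydroxy-3,4,5-trimethoxyphenoxy)acetate; 8 (3,4,5-trimethoxyphenyl)boronic acid
Product: 9 methyl 2-[3,4,5-trimethoxy-2-(3,4,5-trimethoxyphenoxy)phenoxy]acetate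
Conditions: Cu(OAc)2, pyridine, 4 Å MS, CH2Cl2, air, rt
Reagents that add atoms: none
Why: Chan–Lam oxidative etherification. The hindrance lies on the phenol, which this coupling tolerates, while the boronic acid is electron-rich and has no ortho substituent; the neutral conditions at room temperature spare the ester.

Step 5
Reactants: 9 methyl 2-ArO-acetate
Product: 10 2-ArO-acetic acid
Conditions: LiOH, THF–H2O, rt; then 1 M HCl to pH 3
Reagents that add atoms: lithium hydroxide, [Li+].[OH-]
Why: Saponification of an unhindered methyl ester activated by its α-oxygen; aryl ethers are inert.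

Step 6
Reactants: 10 2-ArO-acetic acid; 11 ethoxyacetylene
Product: 14 3-ethoxy-4-ArO-cyclobut-2-en-1-one (racemic), via acid chloride 12 (not isolated), via aryloxyketene 13 (not isolated)
Conditions: (COCl)2, DMF (cat.), CH2Cl2, 0 °C; evaporate; then 11 (3 equiv), Et3N (slow addition), Et2O, 0 °C → rt
Reagents that add atoms: none
Why: Dehydrochlorination of 12 gives ketene 13, which undergoes [2+2] cycloaddition with the ynol ether; the unsubstituted, nucleophilic alkyne carbon attacks the ketene carbonyl carbon, so the ethoxy carbon ends next to the aryloxy carbon. Slow addition of the amine keeps the ketene concentration low against dimerisation, and cold conditions free of Lewis acid disfavour acylation of ring D by 12.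

Step 7
Reactants: 15 ethyl formate; 16 dibromomethane; 17 triisopropylsilyl trifluoromethanesulfonate
Product: 19 (triisopropylsilyloxy)acetylene, via lithium ethynolate 18 (not isolated)
Conditions: 16, lithium 2,2,6,6-tetramethylpiperidide, THF, −78 °C; 15; LiN(SiMe3)2; n-BuLi (1 equiv), −78 → 0 °C; then 17, −78 → 0 °C
Reagents that add atoms: none
Why: Kowalski ester homologation: dibromomethyllithium adds to the ester, the derived dibromo enolate undergoes bromine–lithium exchange and a 1,2-shift (here of hydrogen) to the ynolate. The bulky silyl triflate silylates the ynolate on oxygen and not on carbon.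

Step 8
Reactants: 14 3-ethoxy-4-ArO-cyclobut-2-en-1-one; 19 (triisopropylsilyloxy)acetylene
Product: 24 3-ethoxy-2-ArO-5-(triisopropylsilyloxy)phenol, via vinylketene 20 (not isolated), via vinylcyclobutenone 21 (not isolated), via dienylketene 22 (not isolated), via cyclohexadienone 23 (not isolated)
Conditions: 19 (2 equiv), toluene, 80 → 110 °C, sealed tube, argon
Reagents that add atoms: none
Why: Danheiser benzannulation; the closest known reaction type is the formation of resorcinol monosilyl ethers from cyclobutenones, 3-oxygenated ones included, and silyloxyacetylenes. Heating opens 14 by 4π conrotatory cleavage of the C1–C4 bond to vinylketene 20, the aryloxy donor rotating outward. The ketene C=C of 20 and alkyne 19 then combine in a [2+2] cycloaddition to 21; the unsubstituted alkyne carbon, β to oxygen and so the nucleophile, bonds to the electrophilic ketene carbonyl carbon, which puts the silyloxy carbon next to the former C2 and fixes the 1,3,5 relation of the three new ring oxygens. A second 4π opening of 21 gives dienylketene 22, and ring C, the only ring formed, closes by thermal 6π disrotatory electrocyclisation between the ketene carbon and the carbon bearing the ring D oxygen, after which 23 tautomerises to phenol 24. The former sp3 carbon thus becomes the central carbon of three contiguous oxygens, and the most hindered aryl–O bond is never made by coupling. No stereocentre is created and the racemic centre of 14 is erased. The selectivity required is regiochemical and is secured by the polarisation of 19 and by the fact that only the dienylketene isomer with its chain ends cis can close; the excess of alkyne limits acylation of the product phenol by 20.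

Step 9
Reactants: 24 3-ethoxy-2-ArO-5-(triisopropylsilyloxy)phenol
Product: 25 (3,5-diethoxy-4-ArO-phenoxy)tri(propan-2-yl)silane
Conditions: EtI, K2CO3, DMF, rt
Reagents that add atoms: iodoethane, CCI
Why: Williamson ethylation of the one free phenol under conditions mild enough for the aryl silyl ether. Ethyl is chosen so that ring C becomes symmetrical and both flanking groups fall together in the final dealkylation.

Step 10
Reactants: 25 (3,5-diethoxy-4-ArO-phenoxy)tri(propan-2-yl)silane
Product: 26 3,5-diethoxy-4-ArO-phenol
Conditions: Bu4NF, AcOH, THF, 0 °C → rt
Reagents that add atoms: none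
Why: Fluoride cleaves the Si–O bond and nothing else. Acetic acid protonates the electron-rich phenoxide at once and limits its oxidation by air.

Step 11
Reactants: 27 1-iodo-3,5-dimethoxybenzene
Product: 28 2-bromo-1-iodo-3,5-dimethoxybenzene
Conditions: NBS, MeCN, 0 °C → rt
Reagents that add atoms: N-bromosuccinimide, O=C1CCC(=O)N1Br
Why: Electrophilic aromatic bromination. The position next to iodine is para to one methoxy group, ortho to the other and less crowded than the position between the two methoxy groups, the usual outcome for 1-substituted 3,5-dimethoxybenzenes.

Step 12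
Reactants: 28 2-bromo-1-iodo-3,5-dimethoxybenzene; 29 2,4,6-trimethoxyphenol
Product: 30 2-bromo-1,5-dimethoxy-3-(2,4,6-trimethoxyphenoxy)benzene
Conditions: CuI (10 mol %), picolinic acid (20 mol %), K3PO4, DMSO, 80 °C, argon
Reagents that add atoms: none
Why: Ligand-accelerated Ullmann etherification. The C–I bond reacts well before the C–Br bond, and this catalyst system is suited to phenols with two ortho substituents.

Step 13
Reactants: 26 3,5-diethoxy-4-ArO-phenol; 30 2-bromo-1,5-dimethoxy-3-(2,4,6-trimethoxyphenoxy)benzene
Product: 31 2-[2-(3,5-diethoxy-4-ArO-phenoxy)-3,5-dimethoxyphenoxy]-1,3,5-trimethoxybenzene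
Conditions: CuI (20 mol %), picolinic acid (40 mol %), K3PO4, DMSO, 110 °C, argon
Reagents that add atoms: none
Why: Ullmann etherification in which the hindrance is confined to the aryl bromide and the nucleophile is an unhindered, electron-rich phenol. All other groups are aryl alkyl and diaryl ethers, inert to base and copper.

Step 14
Reactants: 31 2-[2-(3,5-diethoxy-4-ArO-phenoxy)-3,5-dimethoxyphenoxy]-1,3,5-trimethoxybenzene
Product: 32 2-[2-(3,5-dihydroxy-4-{3,4,5-trihydroxy-2-(3,4,5-trihydroxyphenoxy)phenoxy}phenoxy)-3,5-dihydroxyphenoxy]benzene-1,3,5-triol (target)
Conditions: BBr3 (excess), CH2Cl2, −78 °C → rt; then H2O, 0 °C; argon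
Reagents that add atoms: none
Why: Lewis-acid dealkylation: bromide attacks the alkyl carbon of each boron-complexed ether and removes eleven methyl and two ethyl groups. The diaryl ether bonds offer no such site and survive; no stereocentre is involved.

## Compound list

1 | 3,4,5-trimethoxyphenol | COc1cc(O)cc(OC)c1OC | starting material
2 | methyl bromoacetate | COC(=O)CBr | starting material
3 | methyl 2-(3,4,5-trimethoxyphenoxy)acetate | COC(=O)COc1cc(OC)c(OC)c(OC)c1 | intermediate
4 | [2-(2-methoxy-2-oxoethoxy)-4,5,6-trimethoxybenzylidene]dimethylammonium chloride | COC(=O)COc1cc(OC)c(OC)c(OC)c1C=[N+](C)C.[Cl-] | intermediate (not isolated)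
5 | methyl 2-(2-formyl-3,4,5-trimethoxyphenoxy)acetate | COC(=O)COc1cc(OC)c(OC)c(OC)c1C=O | intermediate
6 | methyl 2-[2-(formyloxy)-3,4,5-trimethoxyphenoxy]acetate | COC(=O)COc1cc(OC)c(OC)c(OC)c1OC=O | intermediate (not isolated)
7 | methyl 2-(2-hydroxy-3,4,5-trimethoxyphenoxy)acetate | COC(=O)COc1cc(OC)c(OC)c(OC)c1O | intermediate
8 | (3,4,5-trimethoxyphenyl)boronic acid | COc1cc(B(O)O)cc(OC)c1OC | starting material
9 | methyl 2-[3,4,5-trimethoxy-2-(3,4,5-trimethoxyphenoxy)phenoxy]acetate | COC(=O)COc1cc(OC)c(OC)c(OC)c1Oc1cc(OC)c(OC)c(OC)c1 | intermediate
10 | 2-[3,4,5-trimethoxy-2-(3,4,5-trimethoxyphenoxy)phenoxy]acetic acid | OC(=O)COc1cc(OC)c(OC)c(OC)c1Oc1cc(OC)c(OC)c(OC)c1 | intermediate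
11 | ethoxyacetylene (ethoxyethyne) | C#COCC | starting material
12 | 2-[3,4,5-trimethoxy-2-(3,4,5-trimethoxyphenoxy)phenoxy]acetyl chloride | ClC(=O)COc1cc(OC)c(OC)c(OC)c1Oc1cc(OC)c(OC)c(OC)c1 | intermediate (not isolated)
13 | 2-[3,4,5-trimethoxy-2-(3,4,5-trimethoxyphenoxy)phenoxy]ethen-1-one (aryloxyketene) | O=C=COc1cc(OC)c(OC)c(OC)c1Oc1cc(OC)c(OC)c(OC)c1 | intermediate (not isolated)
14 | 3-ethoxy-4-[3,4,5-trimethoxy-2-(3,4,5-trimethoxyphenoxy)phenoxy]cyclobut-2-en-1-one (racemic) | CCOC1=CC(=O)C1Oc1cc(OC)c(OC)c(OC)c1Oc1cc(OC)c(OC)c(OC)c1 | intermediate
15 | ethyl formate | CCOC=O | starting material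
16 | dibromomethane | BrCBr | starting material
17 | triisopropylsilyl trifluoromethanesulfonate | CC(C)[Si](OS(=O)(=O)C(F)(F)F)(C(C)C)C(C)C | starting material
18 | lithium ethynolate | [Li+].[O-]C#C | intermediate (not isolated)
19 | (triisopropylsilyloxy)acetylene | C#CO[Si](C(C)C)(C(C)C)C(C)C | intermediate
20 | (3Z)-3-ethoxy-4-ArO-buta-1,3-dien-1-one (vinylketene) | O=C=C/C(OCC)=C/Oc1cc(OC)c(OC)c(OC)c1Oc1cc(OC)c(OC)c(OC)c1 | intermediate (not isolated)
21 | 4-[(Z)-1-ethoxy-2-ArO-ethenyl]-3-(triisopropylsilyloxy)cyclobut-2-en-1-one (racemic) | O=C1C=C(O[Si](C(C)C)(C(C)C)C(C)C)C1/C(OCC)=C/Oc1cc(OC)c(OC)c(OC)c1Oc1cc(OC)c(OC)c(OC)c1 | intermediate (not isolated)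
22 | (3E,5Z)-5-ethoxy-6-ArO-3-(triisopropylsilyloxy)hexa-1,3,5-trien-1-one (dienylketene) | O=C=C/C(O[Si](C(C)C)(C(C)C)C(C)C)=C\C(OCC)=C\Oc1cc(OC)c(OC)c(OC)c1Oc1cc(OC)c(OC)c(OC)c1 | intermediate (not isolated)
23 | 5-ethoxy-6-ArO-3-(triisopropylsilyloxy)cyclohexa-2,4-dien-1-one (racemic) | O=C1C=C(O[Si](C(C)C)(C(C)C)C(C)C)C=C(OCC)C1Oc1cc(OC)c(OC)c(OC)c1Oc1cc(OC)c(OC)c(OC)c1 | intermediate (not isolated)
24 | 3-ethoxy-2-[3,4,5-trimethoxy-2-(3,4,5-trimethoxyphenoxy)phenoxy]-5-(triisopropylsilyloxy)phenol | CCOc1cc(O[Si](C(C)C)(C(C)C)C(C)C)cc(O)c1Oc1cc(OC)c(OC)c(OC)c1Oc1cc(OC)c(OC)c(OC)c1 | intermediate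
25 | {3,5-diethoxy-4-[3,4,5-trimethoxy-2-(3,4,5-trimethoxyphenoxy)phenoxy]phenoxy}tri(propan-2-yl)silane | CCOc1cc(O[Si](C(C)C)(C(C)C)C(C)C)cc(OCC)c1Oc1cc(OC)c(OC)c(OC)c1Oc1cc(OC)c(OC)c(OC)c1 | intermediate
26 | 3,5-diethoxy-4-[3,4,5-trimethoxy-2-(3,4,5-trimethoxyphenoxy)phenoxy]phenol | CCOc1cc(O)cc(OCC)c1Oc1cc(OC)c(OC)c(OC)c1Oc1cc(OC)c(OC)c(OC)c1 | intermediate
27 | 1-iodo-3,5-dimethoxybenzene | COc1cc(I)cc(OC)c1 | starting material
28 | 2-bromo-1-iodo-3,5-dimethoxybenzene | COc1cc(OC)c(Br)c(I)c1 | intermediate
29 | 2,4,6-trimethoxyphenol | COc1cc(OC)c(O)c(OC)c1 | starting material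
30 | 2-bromo-1,5-dimethoxy-3-(2,4,6-trimethoxyphenoxy)benzene | COc1cc(OC)c(Br)c(Oc2c(OC)cc(OC)cc2OC)c1 | intermediate
31 | 2-(2-{3,5-diethoxy-4-[3,4,5-trimethoxy-2-(3,4,5-trimethoxyphenoxy)phenoxy]phenoxy}-3,5-dimethoxyphenoxy)-1,3,5-trimethoxybenzene | COc1cc(OC)c(Oc2cc(OC)cc(OC)c2Oc2cc(OCC)c(Oc3cc(OC)c(OC)c(OC)c3Oc3cc(OC)c(OC)c(OC)c3)c(OCC)c2)c(OC)c1 | intermediate
32 | 2-[2-(3,5-dihydroxy-4-{3,4,5-trihydroxy-2-(3,4,5-trihydroxyphenoxy)phenoxy}phenoxy)-3,5-dihydroxyphenoxy]benzene-1,3,5-triol | Oc1cc(O)c(Oc2cc(O)cc(O)c2Oc2cc(O)c(Oc3cc(O)c(O)c(O)c3Oc3cc(O)c(O)c(O)c3)c(O)c2)c(O)c1 | target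

## Step count and least certain steps

Total step count: 14. Longest linear sequence: 11 steps from 1 (steps 1 to 6, 8 to 10, 13 and 14). Step 7 (one step) and steps 11 and 12 (two steps) are side branches.

Step 8 (key step). The electrocyclic opening of the vinylogous-ester cyclobutenone may be too slow at temperatures the terminal silyloxyalkyne tolerates, so that silyl migration or oligomerisation of the alkyne, or acylation of the newly formed phenol by the vinylketene, takes over. The fallback generates the same vinylketene at low temperature by 1,4-dehydrochlorination instead of ring opening. It sets out from 9: Claisen condensation with the lithium enolate of ethyl acetate (LiN(i-Pr)2, THF, −78 °C) should give ethyl 4-ArO-3-oxobutanoate F1. Triethyl orthoformate with catalytic TsOH in ethanol should convert it into the enol ether ethyl (E)-3-ethoxy-4-ArO-but-2-enoate F2, and KOH in aqueous ethanol followed by careful acidification should give (E)-3-ethoxy-4-ArO-but-2-enoic acid F3. 1-Chloro-N,N,2-trimethylprop-1-en-1-amine, which is neutral and spares the enol ether, should give (E)-3-ethoxy-4-ArO-but-2-enoyl chloride F4. Et3N at 0 °C in the presence of 19 should then remove HCl across the γ and carbonyl positions. The route is rejoined at 20, which is trapped by 19 as it forms and carried through 21 to 24 by gentle warming.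

Step 7. The formate adduct may collapse early and take up a second carbenoid; excess base may deprotonate the terminal ynolate, which leads to silylation on carbon; and the volatile, acid-sensitive product may be lost on isolation. The fallback sets out from 17 and keeps a carbon-bound silyl group on the alkyne as a placeholder. Lithium (trimethylsilyl)acetylide is oxidised with lithium tert-butyl peroxide to the ynolate and silylated on oxygen with 17 to give triisopropyl{[2-(trimethylsilyl)ethynyl]oxy}silane F5. F5 replaces 19 in the benzannulation with 14 and should give 3-ethoxy-2-ArO-5-(triisopropylsilyloxy)-6-(trimethylsilyl)phenol F6. Ipso-protodesilylation of this highly activated aryl silane (CF3CO2H, CH2Cl2, 0 °C) returns the route to 24.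

Step 13. Activation of a C–Br bond flanked by two oxygen substituents on an electron-rich ring may be slow, so that hydrodebromination and oxidative degradation of the phenol compete at the temperature required. The fallback reverses the polarity, putting the hindrance on the phenol as in step 4. It sets out from 30 and 26. Bromine–lithium exchange on 30 (n-BuLi, THF, −78 °C), B(OMe)3 and H2O2/NaOH should give 2,4-dimethoxy-6-(2,4,6-trimethoxyphenoxy)phenol F7. Tf2O and pyridine convert 26 into 3,5-diethoxy-4-ArO-phenyl trifluoromethanesulfonate F8, and palladium-catalysed borylation (Pd(OAc)2, XPhos, B2(OH)4, KOAc, EtOH, 80 °C) should give (3,5-diethoxy-4-ArO-phenyl)boronic acid F9. Chan–Lam coupling of F7 with F9 (Cu(OAc)2, pyridine, 4 Å MS, CH2Cl2, air) returns the route to 31.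

## Further compounds

F1 | step 8 | ethyl 4-[3,4,5-trimethoxy-2-(3,4,5-trimethoxyphenoxy)phenoxy]-3-oxobutanoate | CCOC(=O)CC(=O)COc1cc(OC)c(OC)c(OC)c1Oc1cc(OC)c(OC)c(OC)c1
F2 | step 8 | ethyl (E)-3-ethoxy-4-[3,4,5-trimethoxy-2-(3,4,5-trimethoxyphenoxy)phenoxy]but-2-enoate | CCOC(=O)/C=C(/OCC)COc1cc(OC)c(OC)c(OC)c1Oc1cc(OC)c(OC)c(OC)c1
F3 | step 8 | (E)-3-ethoxy-4-[3,4,5-trimethoxy-2-(3,4,5-trimethoxyphenoxy)phenoxy]but-2-enoic acid | OC(=O)/C=C(/OCC)COc1cc(OC)c(OC)c(OC)c1Oc1cc(OC)c(OC)c(OC)c1
F4 | step 8 | (E)-3-ethoxy-4-[3,4,5-trimethoxy-2-(3,4,5-trimethoxyphenoxy)phenoxy]but-2-enoyl chloride | ClC(=O)/C=C(/OCC)COc1cc(OC)c(OC)c(OC)c1Oc1cc(OC)c(OC)c(OC)c1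
F5 | step 7 | triisopropyl{[2-(trimethylsilyl)ethynyl]oxy}silane | C[Si](C)(C)C#CO[Si](C(C)C)(C(C)C)C(C)C
F6 | step 7 | 3-ethoxy-2-[3,4,5-trimethoxy-2-(3,4,5-trimethoxyphenoxy)phenoxy]-5-(triisopropylsilyloxy)-6-(trimethylsilyl)phenol | CCOc1cc(O[Si](C(C)C)(C(C)C)C(C)C)c([Si](C)(C)C)c(O)c1Oc1cc(OC)c(OC)c(OC)c1Oc1cc(OC)c(OC)c(OC)c1
F7 | step 13 | 2,4-dimethoxy-6-(2,4,6-trimethoxyphenoxy)phenol | COc1cc(OC)c(O)c(Oc2c(OC)cc(OC)cc2OC)c1
F8 | step 13 | 3,5-diethoxy-4-[3,4,5-trimethoxy-2-(3,4,5-trimethoxyphenoxy)phenoxy]phenyl trifluoromethanesulfonate | CCOc1cc(OS(=O)(=O)C(F)(F)F)cc(OCC)c1Oc1cc(OC)c(OC)c(OC)c1Oc1cc(OC)c(OC)c(OC)c1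
F9 | step 13 | {3,5-diethoxy-4-[3,4,5-trimethoxy-2-(3,4,5-trimethoxyphenoxy)phenoxy]phenyl}boronic acid | CCOc1cc(B(O)O)cc(OCC)c1Oc1cc(OC)c(OC)c(OC)c1Oc1cc(OC)c(OC)c(OC)c1
A1 | alternative 1 | pentaaryl tetraether with formyl groups on rings B and D | COc1cc(OC)c(Oc2cc(C=O)cc(OC)c2Oc2cc(OC)c(Oc3cc(OC)c(C=O)c(OC)c3Oc3cc(OC)c(OC)c(OC)c3)c(OC)c2)c(OC)c1
A2 | alternative 1 | 2,6-dimethoxybenzene-1,4-diol | COc1cc(O)cc(OC)c1O
A3 | alternative 1 | 4-fluoro-3-methoxy-5-(2,4,6-trimethoxyphenoxy)benzaldehyde | COc1cc(OC)c(Oc2cc(C=O)cc(OC)c2F)c(OC)c1
A4 | alternative 1 | 4-fluoro-2,6-dimethoxy-3-(3,4,5-trimethoxyphenoxy)benzaldehyde | Fc1cc(OC)c(C=O)c(OC)c1Oc1cc(OC)c(OC)c(OC)c1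
A5 | alternative 2 | methyl 3-(aryloxy)-2,4,6-trihydroxybenzoate carrying the permethylated rings B to E | COC(=O)c1c(O)cc(O)c(Oc2cc(OC)cc(OC)c2Oc2cc(OC)c(Oc3cc(OC)c(OC)c(OC)c3Oc3cc(OC)c(OC)c(OC)c3)c(OC)c2)c1O
A6 | alternative 2 | dimethyl 2-(aryloxy)-3,5-dioxoheptanedioate carrying the permethylated rings B to E (racemic) | COC(=O)CC(=O)CC(=O)C(Oc1cc(OC)cc(OC)c1Oc1cc(OC)c(Oc2cc(OC)c(OC)c(OC)c2Oc2cc(OC)c(OC)c(OC)c2)c(OC)c1)C(=O)OC
A7 | alternative 3 | undecamethyl ether of the target with free hydroxyls on rings A and B | Oc1cc(OC)c(Oc2cc(O)cc(OC)c2Oc2cc(OC)c(Oc3cc(OC)c(OC)c(OC)c3Oc3cc(OC)c(OC)c(OC)c3)c(OC)c2)c(OC)c1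
A8 | alternative 3 | undecamethoxy pentamer lacking the para oxygen of ring A and the C5 oxygen of ring B | COc1cccc(OC)c1Oc1cccc(OC)c1Oc1cc(OC)c(Oc2cc(OC)c(OC)c(OC)c2Oc2cc(OC)c(OC)c(OC)c2)c(OC)c1
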